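## Analysis of the target

Actephilol C consists of two phenanthrene-derived halves joined through a 1,4-dioxane. Phenanthrene locants are used throughout, unprimed for the upper half and primed for the lower half. The upper half is a 3,4-dihydrophenanthren-2(1H)-one: C1 carries two methyl groups, C2 is a ketone, C3 is a ketal carbon bearing OMe and O2', and C4 is a benzylic methine bearing O3' on arene carbon C4a; its naphthalene part carries C6–OMe, C7–Me and a free C9–OH, and the carbocycle C1–C2–C3–C4–C4a–C10a is called ring C here. The lower half is a fully aromatic 1',7'-dimethyl-9'-methoxyphenanthrene with a free 6'-OH, whose catechol oxygens O2' and O3' complete the dioxane. The two stereocentres, C3 (S, fully substituted) and C4 (S), are adjacent and cis across the ring fusion, but they differ in robustness: C3 sits next to the ketone and does not ionise easily, whereas C4 is para to the C9 naphthol through C4a and can open reversibly to a para-quinone methide. Sensitive features are the oxidisable phenols and naphthol, the ionisable C4–O bond and the mixed aryl methyl ketal; the ketone lies between two quaternary carbons and cannot enolise in the target. The difficulty lies in creating the C3 ketal carbon with four different substituents in one absolute configuration, in placing the more hindered catechol oxygen O2' on C3 and O3' on C4, and in joining two electron-rich arenes of similar reactivity. The plan rests on the C3–C4 bond: C3 is alpha to the C2 ketone and C4 is an oxygenated carbon beta to it, so this is an aldol bond, and because C1 is quaternary, C3 is the only position at which an open-chain precursor can be enolised.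

## Retrosynthetic reasoning

The last bond to be made is C4–O3'. It is cut first because it forms and breaks reversibly: ionisation of the C4 carbinol of triol 32, assisted by the C9 hydroxyl, gives para-quinone methide 33, and the neighbouring O3' phenol adds to C4 to give 34. C4 therefore needs no control earlier. A trans ring junction is not geometrically excluded for a benzodioxane on a six-membered ring, so cis is not automatic. It is expected because the tether reaches C4 from the face on which C3–O2' stands, because a trans junction would force the C4–O bond into the plane of the naphthalene against C5–H, and because the reversible addition lets the more stable cis ketal accumulate.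

Triol 32 is traced to its tris-silyl ether 31. The oxygens O9, O3' and O6' must be masked during the C–C bond formation, and one fluoride treatment frees all three.

In 31 the C3–C4 bond is cut as an aldol bond, giving keto aldehyde 30, whose C3 acetal carbon already carries OMe and O2' of the complete lower half. Cutting here, and not at a C–O bond of the ketal, means that C3 is created in a C–C bond-forming step from a planar enolate under control of a chiral catalyst, so the racemic acetal centre of 30 is of no consequence. The forward reaction has to enolise a ketone whose alpha carbon bears two oxygens, select one enolate face and close ring C.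

Compound 30 is cut at the C3–O2' acetal bond into hemiacetal 15 and phenol 28; in the forward sense 15 is turned into alpha-chloro ether 29, which alkylates the phenoxide of 28. This is the convergent cut: the halves are of similar size, the bond is a plain O-alkylation, and the methoxy group is already on C3. In 28, O3' is silylated and O2' is free, which fixes the regiochemistry of the bridge.

Hemiacetal 15 holds a naphthaldehyde (C4 on C4a) and a glyoxal hemiacetal (C3). Formylating C4a after the halves are joined was ruled out: that position lies between a quaternary benzylic carbon and a peri hydrogen, and the lower half offers several equally electron-rich positions. Instead the two carbonyl carbons are read as the ends of a C3=C4 double bond: 15 arises through keto dialdehyde 14 from cis-diol 13, and 13 from phenanthrenone 12. One oxidative ring opening thus delivers both carbonyls at the right oxidation level, and only the glyoxal carbon forms a hemiacetal.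

In 12 the C1–CH3 bond is cut, leading to 2-phenanthrol 11 by dearomatising C-methylation. Compound 11 comes from phenanthrol 9 by silylation of O9 (10) and removal of the O2 benzyl group.

In 9 the C9–C10 bond is cut. The forward reaction is the attack of a metalated lateral methyl group on the diethylamide of biaryl 8, which builds the central ring and leaves the C9 oxygen in place.

Biaryl 8 is cut at C4a–C4b into boronate 5 and bromide 7 (Suzuki–Miyaura coupling). Boronate 5 comes from amide 3 through aryllithium 4, and 3 from acid 1 through chloride 2; bromide 7 is the benzyl ether of phenol 6.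

Phenol 28 is taken apart in the same way: 27, 26 and biaryl 25, then boronate 19 and bromide 24. Boronate 19 comes from the shared amide 3 through 16, 17 and aryllithium 18. Bromide 24 comes from the same phenol 6 through 20, 21, formate 22 and 23: O3' enters ortho to the phenol as a formyl group and is converted to the phenol only after the original oxygen (future O2') has been benzylated, so the two catechol oxygens are distinguished by construction.

## Alternatives that were turned down

Alternative 1: The C3–C4 and C1–C2 bonds are cut together, with both catechol oxygens already tethered. In the forward step a fluoride-triggered 1,4-elimination generates an ortho-quinodimethane unit on the naphthalene, which adds to a tethered aryloxy vinyl sulfoxide unit and gives cycloadduct A1. For it: two C–C bonds and two rings (ring C and the dioxane) form at once, and the appropriate enantiomer of the sulfoxide can steer the facial selectivity. Against it: in A1, C1 is a methylene, C2 a sulfinyl-bearing methine and C3 a methine, so the gem-dimethyl group, the ketone and above all the C3 methoxy group are still missing. Once C2 is a ketone, enolisation towards C3 places the C4 aryloxy group beta to the enolate and invites E1cB opening of the dioxane, and methylation at C1 must compete with that pathway. On bonds formed per step this alternative is clearly stronger; the aldol route offers instead a key-step product that has every carbon and oxidation level of the target and is two operations from it.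

Alternative 2: The C3–OMe and C4–O3' bonds are cut, starting from an intact ring C with an O2' enol ether at C3=C4 and a silylated C2 carbinol. A hypervalent iodine oxidant in an alcohol solvent oxidises the naphthol, the solvent adds to C3 to give a quinone methide ketal, and fluoride releases the O3' phenoxide, which closes onto C4 to give A2. For it: no late C–C bond formation, the ketal level is created directly, the closure is the same quinone methide capture used here, and the path to the key intermediate is probably shorter. Against it: C3 depends on 1,2-induction from the C2 silyloxy group on a flat oxocarbenium ion next to a gem-dimethyl carbon, which is hard to predict. The oxidant must also choose the upper naphthol over the equally electron-rich lower half. Finally, A2 has the wrong oxidation level at C2, so a carbinol must be freed and oxidised beside a free naphthol and phenol. The aldol route sets C3 directly under catalyst control and needs no oxidation after the phenols are free.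

Alternative 3: The C3–O2' bond is cut, starting from a C4 aryl ether (O3' on C4) with a free O2' phenol and a dimethyl ketal at C3. A silyl triflate Lewis acid ionises the ketal and the phenol captures the oxocarbenium ion to give diacetate A3. For it: the closure is intramolecular, needs no enolisation of a doubly oxygenated carbon, and A3 is one deacetylation from the target; on the certainty that the key bond forms at all it is stronger than the aldol. Against it: the absolute configuration must be stored at C4, the centre that ionises most readily, and must survive a Lewis acid strong enough to ionise a ketal whose cation is destabilised by the C2 carbonyl. The enantioselective construction of that hindered benzylic aryl ether is a second open problem. The aldol route reverses the roles: the robust centre C3 is set first and the labile centre C4 is allowed to follow.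

Key step: step 23

## Route

Assumption: the (S,S)-enantiomer of the ProPhenol ligand is written in step 23 by analogy with its usual sense of induction; the sense has to be confirmed on the first aldol product, and the antipodal ligand is used if the other enolate face is selected.

Abbreviations: TIPS = triisopropylsilyl, Bn = benzyl, Bpin = 4,4,5,5-tetramethyl-1,3,2-dioxaborolan-2-yl, NMO = N-methylmorpholine N-oxide.

Step 1
Reactants: 1 4-methoxy-3-methylbenzoic acid
Product: 3 N,N-diethyl-4-methoxy-3-methylbenzamide, via acid chloride 2 (not isolated)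
Conditions: (COCl)2, DMF (cat.), CH2Cl2, 0 °C → rt; then Et2NH, Et3N, CH2Cl2, 0 °C → rt
Reagents that add atoms: diethylamine, CCNCC
Why: Acid chloride formation and amidation. The diethylamide later directs the ortho-metalation and serves as the electrophile that closes the central ring.

Step 2
Reactants: 3 N,N-diethyl-4-methoxy-3-methylbenzamide
Product: 5 N,N-diethyl-4-methoxy-5-methyl-2-(4,4,5,5-tetramethyl-1,3,2-dioxaborolan-2-yl)benzamide, via aryllithium 4 (not isolated)
Conditions: s-BuLi, TMEDA, THF, −78 °C; then iPrOBpin, −78 °C → rt; aq. NH4Cl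
Reagents that add atoms: 2-isopropoxy-4,4,5,5-tetramethyl-1,3,2-dioxaborolane, CC(C)OB1OC(C)(C)C(C)(C)O1
Why: Directed ortho-metalation: the amide outranks the methoxy group as director, and of its two ortho positions the one away from the methyl group is accessible, so boron enters at the future C4b.

Step 3
Reactants: 6 4-bromo-2,3-dimethylphenol
Product: 7 1-(benzyloxy)-4-bromo-2,3-dimethylbenzene
Conditions: BnBr, K2CO3, DMF, rt
Reagents that add atoms: benzyl bromide, BrCc1ccccc1
Why: Williamson etherification. Benzyl protects the future O2 through the amide-base cyclisation and is later removed by hydrogenolysis without touching a silyl ether.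

Step 4
Reactants: 5 N,N-diethyl-4-methoxy-5-methyl-2-(4,4,5,5-tetramethyl-1,3,2-dioxaborolan-2-yl)benzamide; 7 1-(benzyloxy)-4-bromo-2,3-dimethylbenzene
Product: 8 2-[4-(benzyloxy)-2,3-dimethylphenyl]-N,N-diethyl-4-methoxy-5-methylbenzamide
Conditions: Pd(OAc)2 (cat.), SPhos (cat.), K3PO4, toluene/H2O, 90 °C
Reagents that add atoms: none
Why: Suzuki–Miyaura coupling forms the C4a–C4b bond; a dialkylbiarylphosphine ligand copes with the two ortho substituents.

Step 5
Reactants: 8 2-[4-(benzyloxy)-2,3-dimethylphenyl]-N,N-diethyl-4-methoxy-5-methylbenzamide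
Product: 9 2-(benzyloxy)-6-methoxy-1,7-dimethylphenanthren-9-ol
Conditions: LiN(iPr)2 (3 equiv), THF, 0 °C → rt; aq. NH4Cl (argon)
Reagents that add atoms: none
Why: Amide-directed remote metalation: the methyl group ortho to the biaryl bond is deprotonated next to the amide, the benzylic anion attacks the amide carbonyl, diethylamide leaves and the ketone tautomerises to the 9-phenanthrol. The second methyl group cannot reach the amide, so its deprotonation is unproductive and reversible.

Step 6
Reactants: 9 2-(benzyloxy)-6-methoxy-1,7-dimethylphenanthren-9-ol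
Product: 10 2-(benzyloxy)-6-methoxy-1,7-dimethyl-9-[(triisopropylsilyl)oxy]phenanthrene
Conditions: TIPSOTf, 2,6-lutidine, CH2Cl2, 0 °C → rt
Reagents that add atoms: triisopropylsilyl trifluoromethanesulfonate, CC(C)[Si](OS(=O)(=O)C(F)(F)F)(C(C)C)C(C)C
Why: Silylation of a peri-hindered phenol with the silyl triflate, done at once because 9-phenanthrols oxidise in air.

Step 7
Reactants: 10 2-(benzyloxy)-6-methoxy-1,7-dimethyl-9-[(triisopropylsilyl)oxy]phenanthrene
Product: 11 6-methoxy-1,7-dimethyl-9-[(triisopropylsilyl)oxy]phenanthren-2-ol
Conditions: H2 (1 atm), 10% Pd/C, EtOAc, rt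
Reagents that add atoms: none
Why: Hydrogenolysis of the benzyl ether; the aryl silyl ether and the phenanthrene 9,10-bond are inert at atmospheric pressure.

Step 8
Reactants: 11 6-methoxy-1,7-dimethyl-9-[(triisopropylsilyl)oxy]phenanthren-2-ol
Product: 12 6-methoxy-1,1,7-trimethyl-9-[(triisopropylsilyl)oxy]phenanthren-2(1H)-one
Conditions: t-BuOK (1.05 equiv), MeI, t-BuOH/toluene, rt
Reagents that add atoms: iodomethane, CI
Why: Alkylative dearomatisation of a 1-alkyl-2-naphthol-type phenoxide: the C1–C2 bond has high double-bond character, and in a hydrogen-bonding, weakly polar medium the phenoxide is methylated at C1 to give the blocked dienone. O-methylation is the competing pathway.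

Step 9
Reactants: 12 6-methoxy-1,1,7-trimethyl-9-[(triisopropylsilyl)oxy]phenanthren-2(1H)-one
Product: 13 (3RS,4RS)-3,4-dihydroxy-6-methoxy-1,1,7-trimethyl-9-[(triisopropylsilyl)oxy]-3,4-dihydrophenanthren-2(1H)-one
Conditions: OsO4 (cat.), NMO, acetone/H2O, rt
Reagents that add atoms: OsO4 (catalytic oxygen carrier), O=[Os](=O)(=O)=O; N-methylmorpholine N-oxide, C[N+]1([O-])CCOCC1; water, O
Why: Catalytic syn-dihydroxylation of the only non-aromatic C=C bond; catalytic OsO4 leaves the naphthalene untouched. The racemic cis-diol is of no stereochemical consequence because both centres are destroyed in step 10.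

Step 10
Reactants: 13 (3RS,4RS)-3,4-dihydroxy-6-methoxy-1,1,7-trimethyl-9-[(triisopropylsilyl)oxy]-3,4-dihydrophenanthren-2(1H)-one
Product: 15 2-(4-hydroxy-4-methoxy-2-methyl-3-oxobutan-2-yl)-7-methoxy-6-methyl-4-[(triisopropylsilyl)oxy]naphthalene-1-carbaldehyde, via keto dialdehyde 14 (not isolated)
Conditions: Pb(OAc)4 (1.0 equiv), CH2Cl2, −20 °C; filter; then MeOH, rt; used crude
Reagents that add atoms: methanol, CO
Why: Criegee glycol cleavage of a cis-diol is fast under anhydrous conditions, and one equivalent of oxidant avoids further cleavage of the alpha-keto aldehyde. Methanol adds only to the glyoxal carbonyl, the most electrophilic one, while the hindered, conjugated naphthaldehyde stays free.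

Step 11
Reactants: 3 N,N-diethyl-4-methoxy-3-methylbenzamide
Product: 16 N,N-diethyl-4-hydroxy-3-methylbenzamide
Conditions: BBr3, CH2Cl2, −78 → 0 °C; then H2O
Reagents that add atoms: none
Why: Lewis-acid cleavage of the aryl methyl ether; the tertiary amide survives. The lower half needs this oxygen as a free phenol in the end.

Step 12
Reactants: 16 N,N-diethyl-4-hydroxy-3-methylbenzamide
Product: 17 N,N-diethyl-3-methyl-4-[(triisopropylsilyl)oxy]benzamide
Conditions: TIPSCl, imidazole, DMF, rt
Reagents that add atoms: chlorotriisopropylsilane, CC(C)[Si](Cl)(C(C)C)C(C)C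
Why: Silylation of the phenol. The bulky silyl ether does not direct lithiation to its own ortho position and withstands the amide bases used later.

Step 13
Reactants: 17 N,N-diethyl-3-methyl-4-[(triisopropylsilyl)oxy]benzamide
Product: 19 N,N-diethyl-5-methyl-2-(4,4,5,5-tetramethyl-1,3,2-dioxaborolan-2-yl)-4-[(triisopropylsilyl)oxy]benzamide, via aryllithium 18 (not isolated)
Conditions: s-BuLi, TMEDA, THF, −78 °C; then iPrOBpin, −78 °C → rt; aq. NH4Cl
Reagents that add atoms: 2-isopropoxy-4,4,5,5-tetramethyl-1,3,2-dioxaborolane, CC(C)OB1OC(C)(C)C(C)(C)O1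
Why: Directed ortho-metalation as in step 2; the amide is the only effective director and the position away from the methyl group is lithiated.

Step 14
Reactants: 6 4-bromo-2,3-dimethylphenol
Product: 20 5-bromo-2-hydroxy-3,4-dimethylbenzaldehyde
Conditions: MgCl2, Et3N, (CH2O)n, MeCN, reflux; aq. HCl
Reagents that add atoms: paraformaldehyde (as formaldehyde), C=O
Why: Magnesium-mediated ortho-formylation of a phenol (Casnati–Skattebøl type). Only one ortho position is free, so the formyl group enters at the carbon that becomes C3'.

Step 15
Reactants: 20 5-bromo-2-hydroxy-3,4-dimethylbenzaldehyde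
Product: 21 2-(benzyloxy)-5-bromo-3,4-dimethylbenzaldehyde
Conditions: BnBr, K2CO3, DMF, rt
Reagents that add atoms: benzyl bromide, BrCc1ccccc1
Why: Williamson etherification places the temporary benzyl group on the oxygen that becomes O2', before the second oxygen exists.

Step 16
Reactants: 21 2-(benzyloxy)-5-bromo-3,4-dimethylbenzaldehyde
Product: 23 2-(benzyloxy)-5-bromo-3,4-dimethylphenol, via aryl formate 22 (not isolated)
Conditions: mCPBA, CH2Cl2, 0 °C → rt; then K2CO3 (cat.), MeOH, rt
Reagents that add atoms: 3-chloroperoxybenzoic acid, OOC(=O)c1cccc(Cl)c1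
Why: Baeyer–Villiger (Dakin-type) oxidation: the electron-rich aryl group migrates to give the formate, and methanolysis frees the phenol that becomes O3'.

Step 17
Reactants: 23 2-(benzyloxy)-5-bromo-3,4-dimethylphenol
Product: 24 [2-(benzyloxy)-5-bromo-3,4-dimethylphenoxy](triisopropyl)silane
Conditions: TIPSCl, imidazole, DMF, rt
Reagents that add atoms: chlorotriisopropylsilane, CC(C)[Si](Cl)(C(C)C)C(C)C
Why: Silylation of the only free phenol; O3' now carries the group that stays until after the key step.

Step 18
Reactants: 19 N,N-diethyl-5-methyl-2-(4,4,5,5-tetramethyl-1,3,2-dioxaborolan-2-yl)-4-[(triisopropylsilyl)oxy]benzamide; 24 [2-(benzyloxy)-5-bromo-3,4-dimethylphenoxy](triisopropyl)silane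
Product: 25 2-{4-(benzyloxy)-2,3-dimethyl-5-[(triisopropylsilyl)oxy]phenyl}-N,N-diethyl-5-methyl-4-[(triisopropylsilyl)oxy]benzamide
Conditions: Pd(OAc)2 (cat.), SPhos (cat.), K3PO4, toluene/H2O, 90 °C
Reagents that add atoms: none
Why: Suzuki–Miyaura coupling forms the C4a'–C4b' bond; phosphate base in a mostly non-polar medium spares the aryl silyl ethers.

Step 19
Reactants: 25 2-{4-(benzyloxy)-2,3-dimethyl-5-[(triisopropylsilyl)oxy]phenyl}-N,N-diethyl-5-methyl-4-[(triisopropylsilyl)oxy]benzamide
Product: 26 2-(benzyloxy)-1,7-dimethyl-3,6-bis[(triisopropylsilyl)oxy]phenanthren-9-ol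
Conditions: LiN(iPr)2 (3 equiv), THF, 0 °C → rt; aq. NH4Cl (argon)
Reagents that add atoms: none
Why: Amide-directed remote metalation and cyclisation as in step 5, closing the central ring of the lower half with the C9' oxygen in place.

Step 20
Reactants: 26 2-(benzyloxy)-1,7-dimethyl-3,6-bis[(triisopropylsilyl)oxy]phenanthren-9-ol
Product: 27 2-(benzyloxy)-9-methoxy-1,7-dimethyl-3,6-bis[(triisopropylsilyl)oxy]phenanthrene
Conditions: MeI, K2CO3, acetone, reflux
Reagents that add atoms: iodomethane, CI
Why: Williamson O-methylation of the phenanthrol installs the 9'-methoxy group; carbonate in acetone does not cleave the aryl silyl ethers.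

Step 21
Reactants: 27 2-(benzyloxy)-9-methoxy-1,7-dimethyl-3,6-bis[(triisopropylsilyl)oxy]phenanthrene
Product: 28 9-methoxy-1,7-dimethyl-3,6-bis[(triisopropylsilyl)oxy]phenanthren-2-ol
Conditions: H2 (1 atm), 10% Pd/C, EtOAc, rt
Reagents that add atoms: none
Why: Hydrogenolysis frees O2'–H alone, under neutral conditions in which the neighbouring silyl group cannot migrate.

Step 22
Reactants: 15 2-(4-hydroxy-4-methoxy-2-methyl-3-oxobutan-2-yl)-7-methoxy-6-methyl-4-[(triisopropylsilyl)oxy]naphthalene-1-carbaldehyde; 28 9-methoxy-1,7-dimethyl-3,6-bis[(triisopropylsilyl)oxy]phenanthren-2-ol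
Product: 30 2-[4-methoxy-4-({9-methoxy-1,7-dimethyl-3,6-bis[(triisopropylsilyl)oxy]phenanthren-2-yl}oxy)-2-methyl-3-oxobutan-2-yl]-7-methoxy-6-methyl-4-[(triisopropylsilyl)oxy]naphthalene-1-carbaldehyde (racemic at the acetal carbon), via chloro ether 29 (not isolated)
Conditions: 15, SOCl2, CH2Cl2, 0 °C → rt, evaporate; then 28, KN(SiMe3)2 (1.0 equiv), THF, −78 → −20 °C
Reagents that add atoms: none
Why: The hemiacetal hydroxyl is exchanged for chloride as in the preparation of alpha-halo ethers, and the chloride, activated both as alpha-halo ether and as alpha-halo ketone, is displaced by the phenoxide in a Williamson-type O-alkylation. The high reactivity allows a low temperature at which 1,2-silyl migration in the phenoxide is slow; the non-enolisable aldehyde is a spectator.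

Step 23
Reactants: 30 2-[4-methoxy-4-({9-methoxy-1,7-dimethyl-3,6-bis[(triisopropylsilyl)oxy]phenanthren-2-yl}oxy)-2-methyl-3-oxobutan-2-yl]-7-methoxy-6-methyl-4-[(triisopropylsilyl)oxy]naphthalene-1-carbaldehyde
Product: 31 (3S,4S)-4-hydroxy-3,6-dimethoxy-3-({9-methoxy-1,7-dimethyl-3,6-bis[(triisopropylsilyl)oxy]phenanthren-2-yl}oxy)-1,1,7-trimethyl-9-[(triisopropylsilyl)oxy]-3,4-dihydrophenanthren-2(1H)-one
Conditions: (S,S)-ProPhenol (20 mol%), Et2Zn (40 mol%), 4 Å MS, THF, 0 °C → rt
Reagents that add atoms: none
Why: Proposed new method: the closest known reaction type is the direct aldol addition of alpha-hydroxy ketones catalysed by the dinuclear complex formed from Et2Zn and ProPhenol; here the donor is an alpha-methoxy-alpha-aryloxy ketone, used intramolecularly to give a fully substituted ketal carbon. One zinc binds the C2 carbonyl oxygen and the methoxy oxygen in a five-membered chelate, which acidifies C3–H for removal by the zinc-bound base and fixes the enolate geometry with O–Zn and OMe cis, while the second zinc activates the naphthaldehyde. The C3–C4 bond then forms in a 6-(enolendo)-exo-trig closure that makes ring C, helped by the gem-dimethyl group at C1. The acetal stereocentre of racemic 30 is erased in the planar enolate, so C3 is decided only by the enolate face that the chiral pocket of the ligand presents to the aldehyde, and the 3S product is intended. The C4 carbinol is drawn 4S but needs no control, because step 25 ionises and resets it. Site selectivity is secured by the substrate, since C1 is quaternary and the aldehyde has no alpha hydrogen, and chelation through the methoxy and not the aryloxy oxygen is expected because the aryl ether oxygen is less basic and is shielded by the C1' methyl and the O3' silyl group. The aldol cannot dehydrate because C3 bears no hydrogen, so retro-aldol is the only reverse path and is limited by the low temperature and the stability of the six-membered ring. Turnover occurs when the zinc aldolate deprotonates the next chelated substrate molecule.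

Step 24
Reactants: 31 (3S,4S)-4-hydroxy-3,6-dimethoxy-3-({9-methoxy-1,7-dimethyl-3,6-bis[(triisopropylsilyl)oxy]phenanthren-2-yl}oxy)-1,1,7-trimethyl-9-[(triisopropylsilyl)oxy]-3,4-dihydrophenanthren-2(1H)-one
Product: 32 (3S,4S)-3-[(3,6-dihydroxy-9-methoxy-1,7-dimethylphenanthren-2-yl)oxy]-4,9-dihydroxy-3,6-dimethoxy-1,1,7-trimethyl-3,4-dihydrophenanthren-2(1H)-one
Conditions: Bu4NF, AcOH (1:1), THF, 0 °C → rt
Reagents that add atoms: none
Why: Fluoride cleaves the three aryl silyl ethers. The acetic acid buffer keeps the C4 hydroxyl protonated, so that no alkoxide is available for retro-aldol opening of ring C; C3 is untouched.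

Step 25
Reactants: 32 (3S,4S)-3-[(3,6-dihydroxy-9-methoxy-1,7-dimethylphenanthren-2-yl)oxy]-4,9-dihydroxy-3,6-dimethoxy-1,1,7-trimethyl-3,4-dihydrophenanthren-2(1H)-one
Product: 34 actephilol C, via para-quinone methide 33 (not isolated)
Conditions: CF3CO2H (cat.), CH2Cl2, 0 °C → rt
Reagents that add atoms: none
Why: Acid ionises the C4 carbinol, para to the C9 hydroxyl, to the quinone methide, and the O3' phenol adds to C4 in a 6-exo-trig oxa-Michael closure (quinone methide capture by a neighbouring phenol is a known way to benzodioxanes). The tether delivers O3' to the face of C4 on which C3–O2' stands, a trans junction would force C4–O into the naphthalene plane against C5–H, and the addition is reversible, so the cis-fused (3S,4S) ketal is expected, with C4 following from C3.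

## Compound list

1 | 4-methoxy-3-methylbenzoic acid | COc1ccc(cc1C)C(=O)O | starting material
2 | 4-methoxy-3-methylbenzoyl chloride | COc1ccc(cc1C)C(Cl)=O | intermediate (not isolated)
3 | N,N-diethyl-4-methoxy-3-methylbenzamide | CCN(CC)C(=O)c1ccc(OC)c(C)c1 | intermediate
4 | [2-(diethylcarbamoyl)-5-methoxy-4-methylphenyl]lithium | [Li]c1cc(OC)c(C)cc1C(=O)N(CC)CC | intermediate (not isolated)
5 | N,N-diethyl-4-methoxy-5-methyl-2-(4,4,5,5-tetramethyl-1,3,2-dioxaborolan-2-yl)benzamide | CCN(CC)C(=O)c1cc(C)c(OC)cc1B1OC(C)(C)C(C)(C)O1 | intermediate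
6 | 4-bromo-2,3-dimethylphenol | Cc1c(C)c(Br)ccc1O | starting material
7 | 1-(benzyloxy)-4-bromo-2,3-dimethylbenzene | Cc1c(C)c(Br)ccc1OCc1ccccc1 | intermediate
8 | 2-[4-(benzyloxy)-2,3-dimethylphenyl]-N,N-diethyl-4-methoxy-5-methylbenzamide | CCN(CC)C(=O)c1cc(C)c(OC)cc1-c1ccc(OCc2ccccc2)c(C)c1C | intermediate
9 | 2-(benzyloxy)-6-methoxy-1,7-dimethylphenanthren-9-ol | COc1cc2c(cc1C)c(O)cc1c(C)c(OCc3ccccc3)ccc12 | intermediate
10 | 2-(benzyloxy)-6-methoxy-1,7-dimethyl-9-[(triisopropylsilyl)oxy]phenanthrene | COc1cc2c(cc1C)c(O[Si](C(C)C)(C(C)C)C(C)C)cc1c(C)c(OCc3ccccc3)ccc12 | intermediate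
11 | 6-methoxy-1,7-dimethyl-9-[(triisopropylsilyl)oxy]phenanthren-2-ol | COc1cc2c(cc1C)c(O[Si](C(C)C)(C(C)C)C(C)C)cc1c(C)c(O)ccc12 | intermediate
12 | 6-methoxy-1,1,7-trimethyl-9-[(triisopropylsilyl)oxy]phenanthren-2(1H)-one | COc1cc2c(cc1C)c(O[Si](C(C)C)(C(C)C)C(C)C)cc1c2C=CC(=O)C1(C)C | intermediate
13 | (3RS,4RS)-3,4-dihydroxy-6-methoxy-1,1,7-trimethyl-9-[(triisopropylsilyl)oxy]-3,4-dihydrophenanthren-2(1H)-one (racemic cis-diol, one enantiomer drawn) | COc1cc2c(cc1C)c(O[Si](C(C)C)(C(C)C)C(C)C)cc1c2[C@H](O)[C@H](O)C(=O)C1(C)C | intermediate
14 | 7-methoxy-6-methyl-2-(2-methyl-3,4-dioxobutan-2-yl)-4-[(triisopropylsilyl)oxy]naphthalene-1-carbaldehyde | COc1cc2c(C=O)c(C(C)(C)C(=O)C=O)cc(O[Si](C(C)C)(C(C)C)C(C)C)c2cc1C | intermediate (not isolated)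
15 | 2-(4-hydroxy-4-methoxy-2-methyl-3-oxobutan-2-yl)-7-methoxy-6-methyl-4-[(triisopropylsilyl)oxy]naphthalene-1-carbaldehyde (racemic hemiacetal) | COc1cc2c(C=O)c(C(C)(C)C(=O)C(O)OC)cc(O[Si](C(C)C)(C(C)C)C(C)C)c2cc1C | intermediate
16 | N,N-diethyl-4-hydroxy-3-methylbenzamide | CCN(CC)C(=O)c1ccc(O)c(C)c1 | intermediate
17 | N,N-diethyl-3-methyl-4-[(triisopropylsilyl)oxy]benzamide | CCN(CC)C(=O)c1ccc(O[Si](C(C)C)(C(C)C)C(C)C)c(C)c1 | intermediate
18 | {2-(diethylcarbamoyl)-4-methyl-5-[(triisopropylsilyl)oxy]phenyl}lithium | [Li]c1cc(O[Si](C(C)C)(C(C)C)C(C)C)c(C)cc1C(=O)N(CC)CC | intermediate (not isolated)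
19 | N,N-diethyl-5-methyl-2-(4,4,5,5-tetramethyl-1,3,2-dioxaborolan-2-yl)-4-[(triisopropylsilyl)oxy]benzamide | CCN(CC)C(=O)c1cc(C)c(O[Si](C(C)C)(C(C)C)C(C)C)cc1B1OC(C)(C)C(C)(C)O1 | intermediate
20 | 5-bromo-2-hydroxy-3,4-dimethylbenzaldehyde | Cc1c(C)c(Br)cc(C=O)c1O | intermediate
21 | 2-(benzyloxy)-5-bromo-3,4-dimethylbenzaldehyde | Cc1c(C)c(Br)cc(C=O)c1OCc1ccccc1 | intermediate
22 | 2-(benzyloxy)-5-bromo-3,4-dimethylphenyl formate | Cc1c(C)c(Br)cc(OC=O)c1OCc1ccccc1 | intermediate (not isolated)
23 | 2-(benzyloxy)-5-bromo-3,4-dimethylphenol | Cc1c(C)c(Br)cc(O)c1OCc1ccccc1 | intermediate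
24 | [2-(benzyloxy)-5-bromo-3,4-dimethylphenoxy](triisopropyl)silane | Cc1c(C)c(Br)cc(O[Si](C(C)C)(C(C)C)C(C)C)c1OCc1ccccc1 | intermediate
25 | 2-{4-(benzyloxy)-2,3-dimethyl-5-[(triisopropylsilyl)oxy]phenyl}-N,N-diethyl-5-methyl-4-[(triisopropylsilyl)oxy]benzamide | CCN(CC)C(=O)c1cc(C)c(O[Si](C(C)C)(C(C)C)C(C)C)cc1-c1cc(O[Si](C(C)C)(C(C)C)C(C)C)c(OCc2ccccc2)c(C)c1C | intermediate
26 | 2-(benzyloxy)-1,7-dimethyl-3,6-bis[(triisopropylsilyl)oxy]phenanthren-9-ol | Cc1cc2c(O)cc3c(C)c(OCc4ccccc4)c(O[Si](C(C)C)(C(C)C)C(C)C)cc3c2cc1O[Si](C(C)C)(C(C)C)C(C)C | intermediate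
27 | 2-(benzyloxy)-9-methoxy-1,7-dimethyl-3,6-bis[(triisopropylsilyl)oxy]phenanthrene | Cc1cc2c(OC)cc3c(C)c(OCc4ccccc4)c(O[Si](C(C)C)(C(C)C)C(C)C)cc3c2cc1O[Si](C(C)C)(C(C)C)C(C)C | intermediate
28 | 9-methoxy-1,7-dimethyl-3,6-bis[(triisopropylsilyl)oxy]phenanthren-2-ol | Cc1cc2c(OC)cc3c(C)c(O)c(O[Si](C(C)C)(C(C)C)C(C)C)cc3c2cc1O[Si](C(C)C)(C(C)C)C(C)C | intermediate
29 | 2-(4-chloro-4-methoxy-2-methyl-3-oxobutan-2-yl)-7-methoxy-6-methyl-4-[(triisopropylsilyl)oxy]naphthalene-1-carbaldehyde (racemic) | COc1cc2c(C=O)c(C(C)(C)C(=O)C(Cl)OC)cc(O[Si](C(C)C)(C(C)C)C(C)C)c2cc1C | intermediate (not isolated)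
30 | 2-[4-methoxy-4-({9-methoxy-1,7-dimethyl-3,6-bis[(triisopropylsilyl)oxy]phenanthren-2-yl}oxy)-2-methyl-3-oxobutan-2-yl]-7-methoxy-6-methyl-4-[(triisopropylsilyl)oxy]naphthalene-1-carbaldehyde (racemic at the acetal carbon) | COc1cc2c(C=O)c(C(C)(C)C(=O)C(OC)Oc3c(O[Si](C(C)C)(C(C)C)C(C)C)cc4c(cc(OC)c5cc(C)c(O[Si](C(C)C)(C(C)C)C(C)C)cc54)c3C)cc(O[Si](C(C)C)(C(C)C)C(C)C)c2cc1C | intermediate
31 | (3S,4S)-4-hydroxy-3,6-dimethoxy-3-({9-methoxy-1,7-dimethyl-3,6-bis[(triisopropylsilyl)oxy]phenanthren-2-yl}oxy)-1,1,7-trimethyl-9-[(triisopropylsilyl)oxy]-3,4-dihydrophenanthren-2(1H)-one | COc1cc2c3c(cc(O[Si](C(C)C)(C(C)C)C(C)C)c2cc1C)C(C)(C)C(=O)[C@@](OC)(Oc1c(O[Si](C(C)C)(C(C)C)C(C)C)cc2c(cc(OC)c4cc(C)c(O[Si](C(C)C)(C(C)C)C(C)C)cc42)c1C)[C@H]3O | intermediate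
32 | (3S,4S)-3-[(3,6-dihydroxy-9-methoxy-1,7-dimethylphenanthren-2-yl)oxy]-4,9-dihydroxy-3,6-dimethoxy-1,1,7-trimethyl-3,4-dihydrophenanthren-2(1H)-one | COc1cc2c3c(cc(O)c2cc1C)C(C)(C)C(=O)[C@@](OC)(Oc1c(O)cc2c(cc(OC)c4cc(C)c(O)cc42)c1C)[C@H]3O | intermediate
33 | (3S)-3-[(3,6-dihydroxy-9-methoxy-1,7-dimethylphenanthren-2-yl)oxy]-3,6-dimethoxy-1,1,7-trimethylphenanthrene-2,9(1H,3H)-dione (para-quinone methide) | COc1cc2c(cc1C)C(=O)C=C1C2=C[C@](OC)(Oc2c(O)cc3c(cc(OC)c4cc(C)c(O)cc43)c2C)C(=O)C1(C)C | intermediate (not isolated)
34 | actephilol C: (3S,4S) cis-fused dioxane joining C3 (through O2') and C4 (through O3') of the upper 9-hydroxy-3,6-dimethoxy-1,1,7-trimethyl-3,4-dihydrophenanthren-2(1H)-one to the lower 6'-hydroxy-9'-methoxy-1',7'-dimethylphenanthrene | COc1cc2c3c(cc(O)c2cc1C)C(C)(C)C(=O)[C@@]1(OC)Oc2c(cc4c(cc(OC)c5cc(C)c(O)cc54)c2C)O[C@@H]31 | target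

## Step count and least certain steps

Total: 25 steps. Longest linear sequence: 13 steps (1, 2, 4 to 10, 22 to 25).

Step 23 (key step). The most likely failure is that the zinc-bound base does not enolise the doubly oxygenated alpha carbon, so that 30 is recovered or the residual ethyl–zinc group adds to the aldehyde. If the aldol does proceed, the enolate faces may be poorly discriminated, or selectivity may be lost through retro-aldol equilibration. Fallback with known chemistry: starting from 30, the ketone is enolised with LiN(SiMe3)2 in THF at −78 °C (amide-base enolisation of alpha-alkoxy carbonyl compounds followed by intramolecular aldol addition) and quenched cold with AcOH to give the racemic aldol F1 as C4 epimers. Preparative chromatography on a chiral stationary phase then supplies the 3S material, both C4 epimers of which are carried on as 31.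

Step 8. The phenoxide may be alkylated on oxygen instead of carbon, returning an aromatic methyl ether, and the alkoxide base may partly cleave the silyl ether. Fallback: starting from 11, the aryloxysulfonium salt is formed with Me2S and N-chlorosuccinimide at −40 °C and treated with Et3N. The resulting ylide rearranges by a [2,3]-sigmatropic shift, which can deliver the CH2SMe group only to carbon C1, giving the 1-(methylsulfanylmethyl) dienone F2. Desulfurisation with deactivated Raney Ni in acetone then gives 12.

Step 10. The alpha-keto aldehyde 14 may be cleaved further by the oxidant, or the three carbonyl groups may form hydrates and cyclic acetals that make 15 ill-defined; a slow dihydroxylation of the conjugated alkene in step 9 belongs to the same risk. Fallback: starting from 12, ozonolysis in CH2Cl2/MeOH at −78 °C with one equivalent of ozone and Me2S work-up. The carbonyl oxide forms at the aryl-bearing C4 and is trapped by the solvent, C3 is released as the glyoxal carbonyl, and reduction gives 15 directly; no new compound is made.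

Step 22. The silyl group may migrate from O3' to O2' in the phenoxide, after which the less hindered O3' would be alkylated and the bridge built with the wrong regiochemistry; decomposition of 29 before it is intercepted is the second risk. Fallback: starting from 15, Cl3CCN and catalytic DBU give the trichloroacetimidate F3. F3 then reacts with 28 under catalytic Me3SiOTf in CH2Cl2 at −40 °C, an acid-promoted imidate displacement of the kind used for aryl glycosides in which the phenol is never deprotonated; this returns to the route at 30.

Step 24. Under basic fluoride a C4 alkoxide may trigger retro-aldol cleavage of the C3–C4 bond, which would also erase C3; uncontrolled intermolecular quinone methide reactions are the second risk. Fallback: starting from 31, the C4 hydroxyl is acetylated (Ac2O, DMAP, pyridine) to the C4 acetate F4, which cannot form an alkoxide. Bu4NF in THF then removes the silyl groups, the C9 phenoxide expels acetate by 1,6-elimination to give 33, and the O3' phenoxide closes the dioxane, rejoining the route at 34.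

## Further compounds

F1 | step 23 | racemic aldol, (3RS)-4-hydroxy-3,6-dimethoxy-3-({9-methoxy-1,7-dimethyl-3,6-bis[(triisopropylsilyl)oxy]phenanthren-2-yl}oxy)-1,1,7-trimethyl-9-[(triisopropylsilyl)oxy]-3,4-dihydrophenanthren-2(1H)-one, both C4 epimers | COc1cc2c3c(cc(O[Si](C(C)C)(C(C)C)C(C)C)c2cc1C)C(C)(C)C(=O)C(OC)(Oc1c(O[Si](C(C)C)(C(C)C)C(C)C)cc2c(cc(OC)c4cc(C)c(O[Si](C(C)C)(C(C)C)C(C)C)cc42)c1C)C3O
F2 | step 8 | 6-methoxy-1,7-dimethyl-1-[(methylsulfanyl)methyl]-9-[(triisopropylsilyl)oxy]phenanthren-2(1H)-one (racemic) | COc1cc2c(cc1C)c(O[Si](C(C)C)(C(C)C)C(C)C)cc1c2C=CC(=O)C1(C)CSC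
F0 | step 10 | none | none
F3 | step 22 | 3-{1-formyl-7-methoxy-6-methyl-4-[(triisopropylsilyl)oxy]naphthalen-2-yl}-1-methoxy-3-methyl-2-oxobutyl 2,2,2-trichloroethanimidate (racemic) | COc1cc2c(C=O)c(C(C)(C)C(=O)C(OC)OC(=N)C(Cl)(Cl)Cl)cc(O[Si](C(C)C)(C(C)C)C(C)C)c2cc1C
F4 | step 24 | (3S,4S)-3,6-dimethoxy-3-({9-methoxy-1,7-dimethyl-3,6-bis[(triisopropylsilyl)oxy]phenanthren-2-yl}oxy)-1,1,7-trimethyl-2-oxo-9-[(triisopropylsilyl)oxy]-1,2,3,4-tetrahydrophenanthren-4-yl acetate | COc1cc2c3c(cc(O[Si](C(C)C)(C(C)C)C(C)C)c2cc1C)C(C)(C)C(=O)[C@@](OC)(Oc1c(O[Si](C(C)C)(C(C)C)C(C)C)cc2c(cc(OC)c4cc(C)c(O[Si](C(C)C)(C(C)C)C(C)C)cc42)c1C)[C@H]3OC(C)=O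
A1 | alternative 1 | Diels–Alder adduct with the cis-fused dioxane in place, C1 methylene, C2 p-tolylsulfinyl (sulfur drawn without its configuration), C3 methine, both phenols as methoxymethyl ethers | COc1cc2c3c(cc(OCOC)c2cc1C)C[C@H](S(=O)c1ccc(C)cc1)[C@H]1Oc2c(cc4c(cc(OC)c5cc(C)c(OCOC)cc54)c2C)O[C@@H]31
A2 | alternative 2 | C2 tert-butyldimethylsilyloxy analogue of actephilol C (silylated C2 carbinol in place of the ketone) | COc1cc2c3c(cc(O)c2cc1C)C(C)(C)[C@@H](O[Si](C)(C)C(C)(C)C)[C@@]1(OC)Oc2c(cc4c(cc(OC)c5cc(C)c(O)cc54)c2C)O[C@@H]31
A3 | alternative 3 | actephilol C 9,6'-diacetate | COc1cc2c3c(cc(OC(C)=O)c2cc1C)C(C)(C)C(=O)[C@@]1(OC)Oc2c(cc4c(cc(OC)c5cc(C)c(OC(C)=O)cc54)c2C)O[C@@H]31
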